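The product G.Q and Q.G.Q can pile up no faster than G and Q can stand together in solution, so I reckoned from those two levels.

    G.Q ⇌ Z (K1 = 0.13, k1 = 0.027 s⁻¹)
    D ⇌ G, rate k2*(cs2 - [G]) while solid is left; crystals form when [G] > cs2 (cs2 = 39 mM, k2 = 0.046 s⁻¹)
    G + Q → G.Q (k3 = 0.089 M⁻¹ s⁻¹)
    Q → L (k4 = 0.0032 s⁻¹)
    Q + G.Q ⇌ Q.G.Q, settled at all times (K5 = 14 M⁻¹)
    J ⇌ Q, rate k6*(cs6 - [Q]) while solid is left; crystals form when [Q] > cs6 (cs6 = 23 mM, k6 = 0.017 s⁻¹)

D 0.10 M; J 0.0900 M; time 10 min

- amounts and yields of G.Q count Q.G.Q too
- given per volume of solution although it is solid: D, J
- at the start none of D is in solution
- at the start none of J is in solution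
- run time (flask): 10 min

- the G.Q and Q.G.Q together standing at 10 min, as a percentage of the D charged
- the change that raises the amount of G.Q and Q.G.Q together at 10 min, in percent of the D charged most ("none" if none brings more than 2 percentage points) (dawn / summer / midnight / winter / none)
- amount of G.Q and Q.G.Q together at 10 min, in percent of the D charged, after midnight

- dawn: doubling the dissolution coefficient of step 2, all else as stated
- summer: doubling the dissolution coefficient of step 6, all else as stated
- midnight: doubling the solubility in step 6, all else as stated
- winter: doubling the solubility in step 2, all else as stated

I held G at its solubility, which makes the loss of Q pseudo-first-order. Q then has a working lifetime, one over the sum of its dissolution coefficient and the two constants consuming it, 42.2 s. That is far shorter than the run, so c_Q levels off at dissolution coefficient times solubility times lifetime, 16.5 mM, and product forms at 0.0573 mM s⁻¹. Holding that level takes 82.6 mM of J by the end, less than the charge, so it lasts. The filling lag is the lifetimes of Q and G together, 64.0 s.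

| Reckoning for the flask | Percent of D charged |
|---|---|
| G and Q both saturated | 47.9% |
| Q at its working level | 34.4% |
| Lag removed: upper bound | 30.7% |
| Z's share taken off: lower bound | 27.2% |

After midnight the level doubles and the demand, 165 mM, exceeds the charge. J becomes the limiting reagent, and its share reaching product caps y at 41.4%. Winter's flask was a different count: G held at twice its solubility with Q at its working level asked for 138 mM of D as dissolved G and product, above the charge, so that level could not be held to the end and I set no figure for winter.

The forecast gave 26.5%, below my bracket, then 36% and winter, because that change “nearly doubles G and sustains the rate for longer”.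

The flask gave 27.3%, inside the bracket, with 36.5% after midnight and winter best, at 16 percentage points. Its y moved 5 points when read at 8.31 min or 11.7 min, so a forecast y could fail there. For the same flask read at 4.0 min, the lifetime gives 8.93% to 10.1%, and it held 9.55%.

The rate constants were chosen freely; what happens was integrated by code.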